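The runs are simulated with made-up constants, and the scatter is random.

Amounts first: the Friday flask held starting material, 0.500 equiv of second substrate, a trace of free enzyme, and less impurity than enzyme.

common to all: starting material 0.10 M; free enzyme 0.042 mol%; impurity 9.6 µM
- Friday's: second substrate 0.50 equiv; temperature 5 °C; the very flask that is asked about, followed so far
- Wednesday's: second substrate 0.50 equiv; temperature 0 °C; run made earlier
- flask: second substrate 0.500 equiv; temperature 5 °C; time 12 h

| run | time / min | target / % |
|---|---|---|
| Friday's | 50.0 | 71.1 |
| Friday's | 120 | 74.2 |
| Friday's | 240 | 74.5 |
| Friday's | 600 | 74.7 |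
| Wednesday's | 50.0 | 62.9 |
| Wednesday's | 120 | 87.9 |
| Wednesday's | 240 | 87.5 |
| Wednesday's | 600 | 87.7 |

(scatter of a reading: 0.3 percentage points)

- alpha: change nothing and wait 4.0 h more
- theta: at 12 h add free enzyme, 50.0% of the amount charged, then wait 4.0 h
- gamma: at 12 h take out 90% of the target then present, then wait 4.0 h
- epsilon: at 12 h raise the temperature by 15 K, then wait 4.0 h

- what is taken out of target is counted as made
- on the list of suspects stand: free enzyme -> unfolded enzyme; starting material + free enzyme <-> complex A; free enzyme + impurity -> spent catalyst; complex A <-> free enzyme + target; second substrate + free enzyme <-> complex B; complex B -> free enzyme + second product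
- additions bring no volume worth counting

1. target, in percent of the starting material first charged, at 12 h
2. the option that brings most further target ("none" if no option brings more than 2 percentage points) (alpha / theta / gamma / epsilon / none)
3. target present, with what was taken out counted in, in percent of the starting material first charged, after alpha
4. target present, with what was taken out counted in, in percent of the starting material first charged, after gamma

I built the flask up one process at a time. First came the main step. Free enzyme carries starting material to target through complex A, and both arrows on that path run both ways. Held at one temperature, such a step stops at one ratio of its two ends (thermodynamic control). Friday's last three readings average 74.5%, which gives 2.92 of target per starting material. I called this the tilt, the ratio [target]/[starting material] at the stop. A tilt of 1 is the even split, the zero of my scale. Wednesday's last three readings average 87.7%, a tilt of 7.13 at 0 °C. So the colder run stood further from zero. That is a steep fall, but I took it as read.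

Then I added second substrate. I expected it to delay target, not to move the ratio of the two ends. Next came the impurity, which could take a quarter of the enzyme. I expected that to slow the flask and leave the tilt alone.

Unfolding came last. If it finished the enzyme early, the stop was a dead stop and my ratio no tilt. Friday's readings moved 0.5 percentage points after 120 min, against a scatter of 0.3 points, and a flat line of that kind fits a dead stop and a balance alike. So the readings did not part the two. I committed to a balance with living enzyme, as a choice and without proof.

So I expected 74.5% at 12 h, and nothing from alpha or theta. Warming should lose target, going by the two tilts. Gamma takes out 90% of the target, which leaves starting material and target together as a pool of 33.0% of the charge. The tilt divides that pool again, and the counted target comes to 91.6%. So I chose gamma.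

The forecast gave 74.6%, 74.7% after alpha and 74.8% after gamma, and it chose theta. Its ground: “Waiting does nothing, and neither does removing product or warming.” My reckoning differs from it on gamma and on the choice.

The Friday flask gave 74.5% at 12 h. The best option was gamma, which brought 17 points, while theta brought 0 points.

    free enzyme → unfolded enzyme (k = 1.15 × 10⁻⁵ s⁻¹, Ea = 278 kJ mol⁻¹)
    starting material + free enzyme ⇌ complex A (K = 9.80 M⁻¹, k = 354 M⁻¹ s⁻¹, Ea = 45.0 kJ mol⁻¹, ΔH = −48.0 kJ mol⁻¹)
    free enzyme + impurity → spent catalyst (k = 5430 M⁻¹ s⁻¹, Ea = 12.0 kJ mol⁻¹)
    complex A ⇌ free enzyme + target (K = 0.298 M, k = 6.01 s⁻¹, Ea = 69.0 kJ mol⁻¹, ΔH = −66.0 kJ mol⁻¹)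
    second substrate + free enzyme ⇌ complex B (K = 530 M⁻¹, k = 263 M⁻¹ s⁻¹, Ea = 40.0 kJ mol⁻¹, ΔH = −2.00 kJ mol⁻¹)
    complex B → free enzyme + second product (k = 1.71 s⁻¹, Ea = 74.0 kJ mol⁻¹)
    (constants at 5 °C)

At 720 min free enzyme in the Friday flask stood at 41.9% of the catalyst charged, and complex A at 10.5%. After gamma the counted target was 91.6%, and the tilt's split of the pool had given 91.6%. At the same temperature with 0.025 M of starting material, the neighbour flask ended with 59.8% target and 40.2% starting material. Its ratio of 1.49 lay below the tilt, with spent catalyst at 91.4% of the catalyst charged.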